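The numbers in the tables are simulated for substances that don't exist; scatter was added.

How much target stands in this flask at 40 min, and which move then adds most?

| flask | substrate | coupling partner | temperature | remark | time |
|---|---|---|---|---|---|
| theta | 0.35 M | 1.1 equiv | 0 °C | the very flask that is asked about, followed so far |  |
| zeta | 0.35 M | 1.1 equiv | −15 °C | run made earlier |  |
| flask | 0.35 M | 1.10 equiv | 0 °C |  | 40 min |

- theta (time / min: target / %, substrate / %): 3.00: 55, 12; 5.00: 54, 4; 8.00: 53, 0; 15.0: 49, 2; 25.0: 50, 0; 40.0: 48, 0
- zeta (time / min: target / %, substrate / %): 6.00: 47, 37; 10.0: 56, 22; 15.0: 61, 11; 30.0: 60, 4; 50.0: 58, 0; 80.0: 49, 1

(each reading ± 1.5 percentage points)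

- cedar: at 40 min raise the temperature by 25 K, then wait 20 min
- larch: at 40 min add coupling partner, 100% of the amount charged, then wait 20 min
- maple: at 40 min take out 90% of the target then present, then wait 20 min
- alder: change nothing and wait 20 min more

- target that was removed still counts
- on the list of suspects stand: substrate + coupling partner -> target; substrate -> side product; target <-> isomer of the product
- additions bring no volume worth counting

- target, in percent of the substrate first charged, at 40 min
- what to do for the largest gain in target; "none" if nothing gains more than 2 percentage points (cedar / larch / maple / alder / none)
- target present, with what was taken out counted in, in percent of the substrate first charged, after larch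
- target present, with what was taken out counted in, in percent of the substrate first charged, after alder

The theta run is this flask, and its late readings lie flat within the scatter, with a mean of 49.0%. Substrate reads 0% at 40.0 min, so I expect larch and alder to stay at that mean too. What can still move target is the isomer, so I want the pool, target plus isomer, which nobody measured.

On the suspects' list the coupling step needs both partners and the side step needs substrate alone. Side product per unit of target therefore grows as coupling partner falls, and summed up, side product equals the loss number (an inverse selectivity factor) times ln(coupling partner charged / coupling partner left), everything in fractions of the substrate charge.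

Two readings give the loss number. The one at 3.00 min gives 0.476, the one at 5.00 min gives 0.622, and they part. The later one cheats: between them substrate fell by 8 percentage points, yet target fell by 1 point, so target was already leaking into isomer. The earlier reading hides less isomer, though still some, so its number runs high and the pool it gives is a floor.

Setting pool plus side product equal to the charge, the mean of the reading and the value the balance returns gives a pool of 0.610, and the balance then closes at 0.995.

If the remaining pool re-divides in today's proportion, maple gains about 8.7 points. Cedar draws on the isomer, which this floor puts at 12 points or more. The colder zeta run already reads 49% and was still falling, which suggests that warmth favours target. I choose cedar, narrowly.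

The forecast says 48.5% now, 47.5% after larch, 47.5% after alder, and maple as best, holding that “Warming only speeds relaxation”.

The simulation gives 48.6% now, 48.6% after larch and 48.6% after alder. Its best move is cedar, gaining 14 points against 11 points for maple.

    substrate + coupling partner → target (k = 0.0340 L mol⁻¹ s⁻¹, Ea = 60.0 kJ mol⁻¹)
    substrate → side product (k = 0.00440 s⁻¹, Ea = 69.0 kJ mol⁻¹)
    target ⇌ isomer of the product (K = 0.360, k = 8.20 × 10⁻⁴ s⁻¹, Ea = 86.0 kJ mol⁻¹, ΔH = −53.0 kJ mol⁻¹)
    (constants at 0 °C)

At the start substrate went 3.0 times as fast to target as to side product. At 40.0 min this flask holds 33.9% side product, and its pool of 66.1% stands above the floor. In the neighbour flask charged with 0.21 M of substrate, the loss number scales up to 0.793, giving a floor of 0.500. The computed pool there is 56.1%, again above it.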